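## Analysis of the target

Target 37 is a daucane sesquiterpene ester: a cyclopentane (ring A) trans-fused to a cycloheptane (ring B), with a 3,4-dimethoxybenzoate, a tertiary carbinol and a trisubstituted epoxide. The skeleton is numbered as follows: C1 is the quaternary fusion carbon with the angular methyl; C2 and C3 are the ring A methylenes; C4 is the isopropyl carbinol; C5 is the fusion CH; C6 carries the ester; C7 is CH2; C8 carries a methyl and the epoxide oxygen; C9 is the epoxide CH; C10 is CH2. Ring A is C1–C5 and ring B is C5–C10 plus C1.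

There are six stereocentres, (1R,4R,5S,6S,8R,9S) in this numbering. With the C1 methyl taken as β, the C4 hydroxyl is β (cis to the methyl across C5), H5 is α (trans fusion), the C6 oxygen is α (cis to H5), the epoxide oxygen is α and the C8 methyl is β.

The epoxide is acid-labile, the aryl ester is sensitive to strong nucleophiles and bases, and the tertiary alcohol is 1,3 to the ester oxygen, so the epoxide has to come last and C4–OH is best kept silylated until late. The hard part is the C4–C5–C1 array: two fully substituted stereocentres flank the fusion CH inside a five-membered ring that is fused to a seven-membered ring.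

The strategy rests on one feature. C1 and C5 are joined by the three-atom bridge C2–C3–C4, and C4 becomes a propargylic tertiary carbinol if C5–C6 is drawn as an alkyne. Ring B is then the union of that alkyne (C5, C6) with the five carbons C7–C8–C9–C10–C1 of a 1-oxygenated vinylcyclopropane. This places a carbonyl equivalent at C9, next to the carbons that must become the C8 methyl-bearing epoxide carbon and the epoxide CH.

## Retrosynthetic reasoning

**Epoxide and C4–OH.** The C8–C9 epoxide of 37 is cut back to the trisubstituted alkene of 36. This is done last because the epoxide would not survive the earlier chemistry. In the chair-like cycloheptene of 36 the axial C1 methyl covers the β face, so a peracid should enter from the α face. The free C4–OH of 36 comes from triethylsilyl ether 35.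

**C8=C9 alkene, ester, H5 and O6.** The C8=C9 alkene of 35 is traced to enol triflate 34, which is reduced after acylation. The triflate is an alkene that is inert to hydroboration, so no ketone protecting group is needed. The C6–O acyl bond is cut to alcohol 32 and acid chloride 33. The C5–H and C6–O bonds of 32 are cut together to the C5=C6 alkene of 30; the forward syn hydroboration from the α face puts H5 and O6 on the same face and sets the trans fusion.

**C8 methyl carbon.** Enol triflate 30 is traced to α-methylene ketone 28 and then to ketone 24. The one-carbon unit is added at C8 through the kinetic enolate; C10 is neopentyl and is deprotonated more slowly. Conjugate hydride addition to 28 then gives only the C8=C9 enolate, so the position of the triflate is not left to an equilibrium. Ketone 24 is the hydrolysis product of silyl enol ether 23.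

**Key disconnection.** In 23 the bonds C1–C5 and C6–C7 are cut, which opens both rings and gives the acyclic enyne 22 with an (E)-alkenyl silyloxycyclopropane. No other cut removes ring A, ring B and the quaternary C1 in one step while leaving C4 as the only stereocentre. The forward rhodium-catalysed (5+2) cycloaddition has to set C1 relative to C4.

**Terminal alkyne C5≡C6.** Enyne 22 comes from aldehyde 21 by one-carbon homologation, and 21 from the primary silyl ether in 20. The alkyne is unveiled last so that only one alkyne is present during carboalumination and no acidic alkyne hydrogen is present during the organolithium step.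

**Vinylcyclopropane.** The C9–C10 bond of 20 (through 19) is cut to alkenyl iodide 14 and the cyclopropanone equivalent 15. Iodide 14 comes from terminal alkyne 12 by methylmetalation, which installs the C1 methyl and fixes the (E) geometry. Alkyne 12 comes from alkene 8 by hydroboration, oxidation and homologation (through 10 and 11).

**C4 stereocentre.** Bis-silyl ether 8 comes from diol 7, and 7 from allylated dioxolanone 6. The C3–C4 bond is cut to the enolate of dioxolanone 3 and allyl bromide 4. Dioxolanone 3 is the acetal of hydroxy acid 2, made from D-valine 1 with retention. The acetal centre stores the configuration while C4 is planar, so the quaternary carbinol is obtained from the chiral pool at full enantiopurity.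

## Alternatives that were turned down

**Alternative 1:** Ring B is cut at C5–C6 and C9–C10 into 3-methylfuran A2 (C6–C9 with the C8 methyl) and the vinylcarbenoid from diazo ester A3 (C5, C1 with its methyl, C10). In the forward step a chiral divalent rhodium carboxylate would cyclopropanate the less substituted furan double bond, and the divinylcyclopropane would rearrange to the oxygen-bridged cycloheptadiene A1.
- In favour: it is a catalytic enantioselective step from very simple materials, and it delivers ring B with both methyl groups and oxygen on C6 and C9 at once. On speed of access to ring B it is stronger than the chosen route.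
- Against: in A1 the carbon C1 is still sp2, so the quaternary C1, the whole of ring A and C4 all remain to be built on a tetrasubstituted enoate. The ether bridge must then be opened so that oxygen stays on C6 only, which means a long and stereochemically open second half.
- Comparison: the chosen strategy makes C1, ring A and ring B in the single step 22 → 23.

**Alternative 2:** Ring A is cut at C4–C5. In the forward step a lithium amide base or an equilibrating base would form the C5 enolate of cycloheptenone A5, which would add to the pendant isopropyl ketone and give the β-hydroxy enone A4.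
- In favour: it uses ordinary carbonyl chemistry, it sets C4 and C5 in one step, and A4 already carries the C6 oxygen and the C8 methyl. On robustness of the individual reactions it is at least as strong.
- Against: the quaternary C1 of A5 needs an asymmetric conjugate addition to a β-substituted seven-membered enone. The aldol is reversible and the product can dehydrate or undergo retro-aldol cleavage. The sense at C4 relative to C1 is not secured. The C7=C8 enone must later be moved to C8=C9.
- Comparison: the chosen strategy takes C4 from D-valine with certainty and needs no alkene transposition.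

**Alternative 3:** Ring B is cut at C7–C8 and C9–C10. In the forward step a monovalent rhodium catalyst would open the C5–C10 bond of the cyclopropane-fused siloxyvinyl ketal A8 and insert propyne A7 to give A6.
- In favour: A6 has the C8 methyl, the C8=C9 alkene and a C6 oxygen in place, so its endgame is shorter than the one chosen here. On step economy after the key step it is stronger.
- Against: the cycloaddition is intermolecular, so the orientation of A7 (methyl on C8 or on C9) is not fixed by the substrate. A8 needs two adjacent fully substituted cyclopropane carbons in enantiopure form. C4 would be set late by isopropyl addition to a hindered ketone, and H5 by a protonation.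
- Comparison: the chosen strategy is intramolecular, so the tether fixes the regiochemistry, and C4 is carried in from the start.

Key step: step 14

Assumption: α and β refer to the skeleton numbering above with the C1 methyl as β; 1-ethoxycyclopropan-1-ol (15) and 3,4-dimethoxybenzoyl chloride (33) are taken as purchasable.

## Route

Step 1
Reactants: 1 D-valine
Product: 2 (2R)-2-hydroxy-3-methylbutanoic acid
Conditions: NaNO2, aq. H2SO4, 0 °C → rt
Reagents that add atoms: water, O
Why: Diazotisation of the α-amino acid; the carboxylate displaces N2 to an α-lactone that water opens, and the two inversions leave the (R) configuration.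

Step 2
Reactants: 2 (2R)-2-hydroxy-3-methylbutanoic acid
Product: 3 (2R,5R)-2-tert-butyl-5-(propan-2-yl)-1,3-dioxolan-4-one
Conditions: t-BuCHO, TsOH (cat.), pentane, reflux with removal of water
Reagents that add atoms: pivalaldehyde, CC(C)(C)C=O
Why: Acid-catalysed acetalisation under thermodynamic control should favour the cis isomer, so the new acetal centre (2R) is set by C5 and stores its configuration.

Step 3
Reactants: 3 (2R,5R)-2-tert-butyl-5-(propan-2-yl)-1,3-dioxolan-4-one; 4 allyl bromide
Product: 6 (2R,5R)-2-tert-butyl-5-(prop-2-en-1-yl)-5-(propan-2-yl)-1,3-dioxolan-4-one, via lithium dioxolanone enolate 5 (not isolated)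
Conditions: LiN(iPr)2, THF, −78 °C; then 4, −78 → −20 °C
Reagents that add atoms: none
Why: Enolate alkylation by self-regeneration of the stereocentre; C5 is planar in 5 and the tert-butyl group blocks its own face, so the allyl group enters trans to it, where the hydrogen was, and the future C4 becomes quaternary with the C3–C4 bond in place.

Step 4
Reactants: 6 (2R,5R)-2-tert-butyl-5-(prop-2-en-1-yl)-5-(propan-2-yl)-1,3-dioxolan-4-one
Product: 7 (2R)-2-(propan-2-yl)pent-4-ene-1,2-diol
Conditions: LiAlH4, Et2O, 0 °C → rt
Reagents that add atoms: none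
Why: Hydride reduction of the lactone carbonyl to CH2OH; the acetal carbon is released and reduced to neopentyl alcohol, and the quaternary centre is untouched.

Step 5
Reactants: 7 (2R)-2-(propan-2-yl)pent-4-ene-1,2-diol
Product: 8 (4R)-4-(propan-2-yl)-4,5-bis(triethylsilyloxy)pent-1-ene
Conditions: Et3SiOTf, 2,6-lutidine, CH2Cl2, −78 → 0 °C
Reagents that add atoms: triethylsilyl trifluoromethanesulfonate, CC[Si](CC)(CC)OS(=O)(=O)C(F)(F)F
Why: Silyl triflate silylation is strong enough for the hindered tertiary alcohol; the primary silyl ether is the latent C5 aldehyde and the tertiary one is the C4 protecting group of the key step.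

Step 6
Reactants: 8 (4R)-4-(propan-2-yl)-4,5-bis(triethylsilyloxy)pent-1-ene
Product: 10 (4R)-4-(propan-2-yl)-4,5-bis(triethylsilyloxy)pentan-1-ol, via B-alkyl-9-borabicyclononane 9 (not isolated)
Conditions: 9-BBN, THF, 0 °C → rt; then NaBO3·4H2O, H2O, rt
Reagents that add atoms: sodium perborate, [Na+].[Na+].O[B-]1(O)OO[B-](O)(O)OO1
Why: Anti-Markovnikov hydroboration of the terminal alkene and mild perborate oxidation, which spares the primary silyl ether; the new CH2OH carbon is C1 of the skeleton.

Step 7
Reactants: 10 (4R)-4-(propan-2-yl)-4,5-bis(triethylsilyloxy)pentan-1-ol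
Product: 11 (4R)-4-(propan-2-yl)-4,5-bis(triethylsilyloxy)pentanal
Conditions: Dess–Martin periodinane, NaHCO3, CH2Cl2, 0 °C → rt
Reagents that add atoms: none
Why: Buffered Dess–Martin oxidation of a primary alcohol; silyl ethers are stable under these neutral conditions.

Step 8
Reactants: 11 (4R)-4-(propan-2-yl)-4,5-bis(triethylsilyloxy)pentanal
Product: 12 (5R)-5-(propan-2-yl)-5,6-bis(triethylsilyloxy)hex-1-yne
Conditions: MeC(O)C(N2)P(O)(OMe)2, K2CO3, MeOH, 0 °C → rt
Reagents that add atoms: dimethyl (1-diazo-2-oxopropyl)phosphonate, COP(=O)(OC)C(=[N+]=[N-])C(C)=O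
Why: Ohira–Bestmann (Seyferth–Gilbert) homologation of the aldehyde to the terminal alkyne; the added carbon is C10.

Step 9
Reactants: 12 (5R)-5-(propan-2-yl)-5,6-bis(triethylsilyloxy)hex-1-yne
Product: 14 (1E,5R)-1-iodo-2-methyl-5-(propan-2-yl)-5,6-bis(triethylsilyloxy)hex-1-ene, via dimethylalkenylalane 13 (not isolated)
Conditions: Me3Al, Cp2ZrCl2 (cat.), CH2Cl2, 0 °C → rt; then I2, THF, −30 °C
Reagents that add atoms: trimethylaluminium, C[Al](C)C; iodine, II
Why: Negishi zirconium-catalysed carboalumination adds methyl and aluminium syn across the terminal alkyne with methyl on the internal carbon, and iodinolysis proceeds with retention, so the C1 methyl and the (E) geometry are fixed.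

Step 10
Reactants: 14 (1E,5R)-1-iodo-2-methyl-5-(propan-2-yl)-5,6-bis(triethylsilyloxy)hex-1-ene; 15 1-ethoxycyclopropan-1-ol
Product: 19 1-[(1E,5R)-2-methyl-5-(propan-2-yl)-5,6-bis(triethylsilyloxy)hex-1-en-1-yl]cyclopropan-1-ol, via alkenyllithium 16 (not isolated), via bromomagnesium 1-ethoxycyclopropan-1-olate 17 (not isolated), via cyclopropanone 18 (not isolated)
Conditions: 14, t-BuLi (2 equiv), Et2O, −78 °C; 15 pretreated with MeMgBr (THF, 0 °C); combine, −78 °C → rt; aq. NH4Cl
Reagents that add atoms: none
Why: Iodine–lithium exchange with retention of alkene geometry, then 1,2-addition of the alkenyl metal to cyclopropanone released from its magnesium hemiacetal salt; this forms C9–C10.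

Step 11
Reactants: 19 1-[(1E,5R)-2-methyl-5-(propan-2-yl)-5,6-bis(triethylsilyloxy)hex-1-en-1-yl]cyclopropan-1-ol
Product: 20 tert-butyl(dimethyl)silyl ether of 19
Conditions: t-BuMe2SiOTf, 2,6-lutidine, CH2Cl2, −78 °C
Reagents that add atoms: tert-butyldimethylsilyl trifluoromethanesulfonate, CC(C)(C)[Si](C)(C)OS(=O)(=O)C(F)(F)F
Why: Silylation of the tertiary cyclopropanol under buffered conditions, which avoids acid-induced ring expansion of the 1-alkenylcyclopropanol and gives the siloxy group that activates the cyclopropane in the key step.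

Step 12
Reactants: 20 tert-butyl(dimethyl)silyl ether of 19
Product: 21 (2R,5E)-6-[1-(tert-butyldimethylsilyloxy)cyclopropyl]-5-methyl-2-(propan-2-yl)-2-(triethylsilyloxy)hex-5-enal
Conditions: (COCl)2, DMSO, CH2Cl2, −78 → −30 °C; then Et3N, −78 °C → rt
Reagents that add atoms: none
Why: Swern oxidation applied directly to a primary triethylsilyl ether; the activated sulfoxide attacks the least hindered silyl ether oxygen, while the tertiary triethylsilyl and tert-butyldimethylsilyl ethers are too hindered to react.

Step 13
Reactants: 21 (2R,5E)-6-[1-(tert-butyldimethylsilyloxy)cyclopropyl]-5-methyl-2-(propan-2-yl)-2-(triethylsilyloxy)hex-5-enal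
Product: 22 enyne tert-butyl(dimethyl){1-[(1E,5R)-2-methyl-5-(propan-2-yl)-5-(triethylsilyloxy)hept-1-en-6-yn-1-yl]cyclopropoxy}silane
Conditions: MeC(O)C(N2)P(O)(OMe)2, K2CO3, MeOH, 0 °C → rt
Reagents that add atoms: dimethyl (1-diazo-2-oxopropyl)phosphonate, COP(=O)(OC)C(=[N+]=[N-])C(C)=O
Why: Ohira–Bestmann homologation; the aldehyde carbon is quaternary at its α-position, so it cannot epimerise under the basic conditions, and the added carbon is C6.

Step 14
Reactants: 22 enyne tert-butyl(dimethyl){1-[(1E,5R)-2-methyl-5-(propan-2-yl)-5-(triethylsilyloxy)hept-1-en-6-yn-1-yl]cyclopropoxy}silane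
Product: 23 bicyclic silyl enol ether (1R,4R)-9-(tert-butyldimethylsilyloxy)-1-methyl-4-(propan-2-yl)-4-(triethylsilyloxy)bicyclo[5.3.0]deca-5,9-diene (skeleton numbering)
Conditions: [Rh(CO)2Cl]2 (5 mol%), toluene, 80 °C
Reagents that add atoms: none
Why: Monovalent rhodium binds the vinylcyclopropane and cleaves a cyclopropane bond at the siloxy-bearing carbon with release of strain, giving a trivalent rhodium metallacycle with a π-allyl over C1–C10–C9 and a σ-bond to C7. The tethered alkyne then inserts at the allyl terminus C1, which forms C1–C5 and closes ring A in a 5-exo sense through the C2–C3–C4 tether. Reductive elimination between C6 and C7 closes ring B as the seven-membered (5+2) adduct and returns monovalent rhodium. The closest known reaction type is the rhodium-catalysed intramolecular vinylcyclopropane–alkyne (5+2) cycloaddition, here with a siloxy-activated cyclopropane and a trisubstituted alkene. The only new stereocentre is C1, and the controlling element is C4. In the insertion transition state the forming five-membered ring places the C1 methyl pseudo-axial and the rhodium-bound C10 outward; the methyl should avoid the larger isopropyl group on C4 and so end up cis to the silyloxy group. The step needs this facial selectivity and needs insertion to be faster than unproductive opening of the cyclopropane. The tether fixes the regiochemistry, the two cyclopropane CH2 groups are equivalent, and the siloxy group both accelerates the cleavage and leaves C9 as an enol ether.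

Step 15
Reactants: 23 bicyclic silyl enol ether (1R,4R)
Product: 24 (1R,4R)-1-methyl-4-(propan-2-yl)-4-(triethylsilyloxy)bicyclo[5.3.0]dec-5-en-9-one
Conditions: Bu4NF, AcOH, THF, −20 °C
Reagents that add atoms: none
Why: Buffered fluoride cleaves the silyl enol ether much faster than the hindered tertiary triethylsilyl ether, and protonation at C10 gives the C9 ketone, which is not conjugated with C5=C6.

Step 16
Reactants: 24 (1R,4R)-1-methyl-4-(propan-2-yl)-4-(triethylsilyloxy)bicyclo[5.3.0]dec-5-en-9-one
Product: 28 (1R,4R)-1-methyl-8-methylidene-4-(propan-2-yl)-4-(triethylsilyloxy)bicyclo[5.3.0]dec-5-en-9-one, via lithium C8 enolate 25 (not isolated), via Mannich base 26 (not isolated), via trimethylammonium iodide 27 (not isolated)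
Conditions: LiN(iPr)2, THF, −78 °C; CH2=NMe2+ I−, −78 °C → rt; then MeI, CH2Cl2, rt; then aq. NaHCO3
Reagents that add atoms: dimethyl(methylidene)ammonium iodide (Eschenmoser's salt), C=[N+](C)C.[I-]
Why: Kinetic deprotonation should occur at C8 because C10 is neopentyl; the Mannich reaction with the iminium salt, quaternisation and β-elimination give the α-methylene ketone, whose new carbon is the future C8 methyl.

Step 17
Reactants: 28 (1R,4R)-1-methyl-8-methylidene-4-(propan-2-yl)-4-(triethylsilyloxy)bicyclo[5.3.0]dec-5-en-9-one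
Product: 30 (1R,4R)-1,8-dimethyl-4-(propan-2-yl)-4-(triethylsilyloxy)bicyclo[5.3.0]deca-5,8-dien-9-yl trifluoromethanesulfonate, via lithium C8=C9 enolate 29 (not isolated)
Conditions: LiBH(s-Bu)3, THF, −78 °C; then PhNTf2, −78 → 0 °C
Reagents that add atoms: N-phenylbis(trifluoromethanesulfonimide), O=S(=O)(N(c1ccccc1)S(=O)(=O)C(F)(F)F)C(F)(F)F
Why: Conjugate hydride addition to the unhindered methylene terminus forms only the C8=C9 enolate, which is trapped on oxygen as the enol triflate, so the place of the later alkene does not depend on an enolate equilibrium.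

Step 18
Reactants: 30 enol triflate (1R,4R)
Product: 32 (1R,4R,5S,6S)-6-hydroxy-1,8-dimethyl-4-(propan-2-yl)-4-(triethylsilyloxy)bicyclo[5.3.0]dec-8-en-9-yl trifluoromethanesulfonate, via C6 alkylborane 31 (not isolated)
Conditions: BH3·THF, THF, 0 °C → rt; then NaBO3·4H2O, H2O, rt
Reagents that add atoms: sodium perborate, [Na+].[Na+].O[B-]1(O)OO[B-](O)(O)OO1
Why: Hydroboration–oxidation; the tetrasubstituted, electron-poor enol triflate alkene should not react with borane, so only C5=C6 is attacked, with boron at the less substituted C6. The pseudo-axial C1 methyl and the C4 silyloxy group cover the β face, as the angular methyl does in Δ5-steroids, so syn addition from the α face should set H5 and O6 together.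

Step 19
Reactants: 32 alcohol (1R,4R,5S,6S); 33 3,4-dimethoxybenzoyl chloride
Product: 34 (1R,4R,5S,6S)-1,8-dimethyl-4-(propan-2-yl)-4-(triethylsilyloxy)-9-(trifluoromethanesulfonyloxy)bicyclo[5.3.0]dec-8-en-6-yl 3,4-dimethoxybenzoate
Conditions: 33, DMAP, Et3N, CH2Cl2, rt → 40 °C
Reagents that add atoms: none
Why: DMAP-catalysed acylation of the only free hydroxyl; the configuration at C6 is not touched.

Step 20
Reactants: 34 enol triflate ester (1R,4R,5S,6S)
Product: 35 (1R,4R,5S,6S)-1,8-dimethyl-4-(propan-2-yl)-4-(triethylsilyloxy)bicyclo[5.3.0]dec-8-en-6-yl 3,4-dimethoxybenzoate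
Conditions: Pd(OAc)2 (cat.), PPh3, Bu3N, HCO2H, DMF, 60 °C
Reagents that add atoms: none
Why: Palladium-catalysed formate reduction of an enol triflate; oxidative addition to zerovalent palladium, exchange of triflate for formate, loss of CO2 and reductive elimination of C–H give the C8=C9 alkene without touching the aryl ester.

Step 21
Reactants: 35 silyl ether (1R,4R,5S,6S)
Product: 36 (1R,4R,5S,6S)-4-hydroxy-1,8-dimethyl-4-(propan-2-yl)bicyclo[5.3.0]dec-8-en-6-yl 3,4-dimethoxybenzoate
Conditions: HF·pyridine, pyridine, THF, 0 °C → rt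
Reagents that add atoms: none
Why: Fluoride-mediated cleavage of the tertiary triethylsilyl ether under buffered, non-basic conditions, which leave the ester in place and avoid acyl migration to the freed hydroxyl.

Step 22
Reactants: 36 alkene (1R,4R,5S,6S)
Product: 37 target (1R,4R,5S,6S,8R,9S)-8,9-epoxy-4-hydroxy-1,8-dimethyl-4-(propan-2-yl)bicyclo[5.3.0]decan-6-yl 3,4-dimethoxybenzoate
Conditions: mCPBA, NaHCO3, CH2Cl2, 0 °C
Reagents that add atoms: 3-chloroperoxybenzoic acid, OOC(=O)c1cccc(Cl)c1
Why: Prilezhaev epoxidation of the only alkene; in the chair-like cycloheptene the axial C1 methyl shields the β face and the equatorial C6 ester points outward, so the oxygen should be delivered to the α face and set C8 and C9 together.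

## Compound list

1 | D-valine, (2R)-2-amino-3-methylbutanoic acid | CC(C)[C@@H](N)C(=O)O | starting material
2 | (2R)-2-hydroxy-3-methylbutanoic acid | CC(C)[C@@H](O)C(=O)O | intermediate
3 | (2R,5R)-2-tert-butyl-5-(propan-2-yl)-1,3-dioxolan-4-one (cis) | CC(C)[C@H]1O[C@@H](C(C)(C)C)OC1=O | intermediate
4 | allyl bromide (3-bromoprop-1-ene) | C=CCBr | starting material
5 | lithium enolate of 3 (lithium (2R)-2-tert-butyl-5-(propan-2-yl)-1,3-dioxol-4-olate) | CC(C)C1=C(O[Li])O[C@H](C(C)(C)C)O1 | intermediate
6 | (2R,5R)-2-tert-butyl-5-(prop-2-en-1-yl)-5-(propan-2-yl)-1,3-dioxolan-4-one | C=CC[C@]1(C(C)C)O[C@@H](C(C)(C)C)OC1=O | intermediate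
7 | (2R)-2-(propan-2-yl)pent-4-ene-1,2-diol | OC[C@](O)(C(C)C)CC=C | intermediate
8 | (4R)-4-(propan-2-yl)-4,5-bis(triethylsilyloxy)pent-1-ene | CC[Si](CC)(CC)OC[C@](O[Si](CC)(CC)CC)(C(C)C)CC=C | intermediate
9 | 9-[(4R)-4-(propan-2-yl)-4,5-bis(triethylsilyloxy)pentyl]-9-borabicyclo[3.3.1]nonane | CC[Si](CC)(CC)OC[C@](O[Si](CC)(CC)CC)(C(C)C)CCCB1C2CCCC1CCC2 | intermediate
10 | (4R)-4-(propan-2-yl)-4,5-bis(triethylsilyloxy)pentan-1-ol | CC[Si](CC)(CC)OC[C@](O[Si](CC)(CC)CC)(C(C)C)CCCO | intermediate
11 | (4R)-4-(propan-2-yl)-4,5-bis(triethylsilyloxy)pentanal | CC[Si](CC)(CC)OC[C@](O[Si](CC)(CC)CC)(C(C)C)CCC=O | intermediate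
12 | (5R)-5-(propan-2-yl)-5,6-bis(triethylsilyloxy)hex-1-yne | CC[Si](CC)(CC)OC[C@](O[Si](CC)(CC)CC)(C(C)C)CCC#C | intermediate
13 | dimethyl[(1E,5R)-2-methyl-5-(propan-2-yl)-5,6-bis(triethylsilyloxy)hex-1-en-1-yl]alumane | CC[Si](CC)(CC)OC[C@](O[Si](CC)(CC)CC)(C(C)C)CC/C(C)=C/[Al](C)C | intermediate
14 | (1E,5R)-1-iodo-2-methyl-5-(propan-2-yl)-5,6-bis(triethylsilyloxy)hex-1-ene | CC[Si](CC)(CC)OC[C@](O[Si](CC)(CC)CC)(C(C)C)CC/C(C)=C/I | intermediate
15 | 1-ethoxycyclopropan-1-ol | CCOC1(O)CC1 | starting material
16 | [(1E,5R)-2-methyl-5-(propan-2-yl)-5,6-bis(triethylsilyloxy)hex-1-en-1-yl]lithium | CC[Si](CC)(CC)OC[C@](O[Si](CC)(CC)CC)(C(C)C)CC/C(C)=C/[Li] | intermediate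
17 | bromomagnesium 1-ethoxycyclopropan-1-olate | CCOC1(O[Mg]Br)CC1 | intermediate
18 | cyclopropanone | O=C1CC1 | intermediate
19 | 1-[(1E,5R)-2-methyl-5-(propan-2-yl)-5,6-bis(triethylsilyloxy)hex-1-en-1-yl]cyclopropan-1-ol | CC[Si](CC)(CC)OC[C@](O[Si](CC)(CC)CC)(C(C)C)CC/C(C)=C/C1(O)CC1 | intermediate
20 | tert-butyl(dimethyl){1-[(1E,5R)-2-methyl-5-(propan-2-yl)-5,6-bis(triethylsilyloxy)hex-1-en-1-yl]cyclopropoxy}silane | CC[Si](CC)(CC)OC[C@](O[Si](CC)(CC)CC)(C(C)C)CC/C(C)=C/C1(O[Si](C)(C)C(C)(C)C)CC1 | intermediate
21 | (2R,5E)-6-[1-(tert-butyldimethylsilyloxy)cyclopropyl]-5-methyl-2-(propan-2-yl)-2-(triethylsilyloxy)hex-5-enal | O=C[C@](O[Si](CC)(CC)CC)(C(C)C)CC/C(C)=C/C1(O[Si](C)(C)C(C)(C)C)CC1 | intermediate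
22 | tert-butyl(dimethyl){1-[(1E,5R)-2-methyl-5-(propan-2-yl)-5-(triethylsilyloxy)hept-1-en-6-yn-1-yl]cyclopropoxy}silane (key-step precursor) | C#C[C@](O[Si](CC)(CC)CC)(C(C)C)CC/C(C)=C/C1(O[Si](C)(C)C(C)(C)C)CC1 | intermediate
23 | (1R,4R)-9-(tert-butyldimethylsilyloxy)-1-methyl-4-(propan-2-yl)-4-(triethylsilyloxy)bicyclo[5.3.0]deca-5,9-diene, skeleton numbering (key-step product) | CC(C)(C)[Si](C)(C)OC1=C[C@@]2(C)CC[C@@](O[Si](CC)(CC)CC)(C(C)C)C2=CCC1 | intermediate
24 | (1R,4R)-1-methyl-4-(propan-2-yl)-4-(triethylsilyloxy)bicyclo[5.3.0]dec-5-en-9-one | O=C1C[C@@]2(C)CC[C@@](O[Si](CC)(CC)CC)(C(C)C)C2=CCC1 | intermediate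
25 | lithium C8=C9 enolate of 24 | [Li]OC=1C[C@@]2(C)CC[C@@](O[Si](CC)(CC)CC)(C(C)C)C2=CCC=1 | intermediate
26 | 8-[(dimethylamino)methyl] derivative of 24 (C8 epimers) | O=C1C[C@@]2(C)CC[C@@](O[Si](CC)(CC)CC)(C(C)C)C2=CCC1CN(C)C | intermediate
27 | 8-[(trimethylammonio)methyl] derivative of 24, iodide (C8 epimers) | O=C1C[C@@]2(C)CC[C@@](O[Si](CC)(CC)CC)(C(C)C)C2=CCC1C[N+](C)(C)C.[I-] | intermediate
28 | (1R,4R)-1-methyl-8-methylidene-4-(propan-2-yl)-4-(triethylsilyloxy)bicyclo[5.3.0]dec-5-en-9-one | O=C1C[C@@]2(C)CC[C@@](O[Si](CC)(CC)CC)(C(C)C)C2=CCC1=C | intermediate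
29 | lithium (1R,4R)-1,8-dimethyl-4-(propan-2-yl)-4-(triethylsilyloxy)bicyclo[5.3.0]deca-5,8-dien-9-olate | CC1=C(O[Li])C[C@@]2(C)CC[C@@](O[Si](CC)(CC)CC)(C(C)C)C2=CC1 | intermediate
30 | (1R,4R)-1,8-dimethyl-4-(propan-2-yl)-4-(triethylsilyloxy)bicyclo[5.3.0]deca-5,8-dien-9-yl trifluoromethanesulfonate | CC1=C(OS(=O)(=O)C(F)(F)F)C[C@@]2(C)CC[C@@](O[Si](CC)(CC)CC)(C(C)C)C2=CC1 | intermediate
31 | C6 alkylborane from 30 (6α-boryl, 5α-H) | B[C@H]2CC(C)=C(OS(=O)(=O)C(F)(F)F)C[C@@]3(C)CC[C@@](O[Si](CC)(CC)CC)(C(C)C)[C@H]23 | intermediate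
32 | (1R,4R,5S,6S)-6-hydroxy-1,8-dimethyl-4-(propan-2-yl)-4-(triethylsilyloxy)bicyclo[5.3.0]dec-8-en-9-yl trifluoromethanesulfonate | O[C@H]2CC(C)=C(OS(=O)(=O)C(F)(F)F)C[C@@]3(C)CC[C@@](O[Si](CC)(CC)CC)(C(C)C)[C@H]23 | intermediate
33 | 3,4-dimethoxybenzoyl chloride | COc1ccc(C(Cl)=O)cc1OC | starting material
34 | (1R,4R,5S,6S)-1,8-dimethyl-4-(propan-2-yl)-4-(triethylsilyloxy)-9-(trifluoromethanesulfonyloxy)bicyclo[5.3.0]dec-8-en-6-yl 3,4-dimethoxybenzoate | COc1ccc(C(=O)O[C@H]2CC(C)=C(OS(=O)(=O)C(F)(F)F)C[C@@]3(C)CC[C@@](O[Si](CC)(CC)CC)(C(C)C)[C@H]23)cc1OC | intermediate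
35 | (1R,4R,5S,6S)-1,8-dimethyl-4-(propan-2-yl)-4-(triethylsilyloxy)bicyclo[5.3.0]dec-8-en-6-yl 3,4-dimethoxybenzoate | COc1ccc(C(=O)O[C@H]2CC(C)=CC[C@@]3(C)CC[C@@](O[Si](CC)(CC)CC)(C(C)C)[C@H]23)cc1OC | intermediate
36 | (1R,4R,5S,6S)-4-hydroxy-1,8-dimethyl-4-(propan-2-yl)bicyclo[5.3.0]dec-8-en-6-yl 3,4-dimethoxybenzoate | COc1ccc(C(=O)O[C@H]2CC(C)=CC[C@@]3(C)CC[C@@](O)(C(C)C)[C@H]23)cc1OC | intermediate
37 | (1R,4R,5S,6S,8R,9S)-8,9-epoxy-4-hydroxy-1,8-dimethyl-4-(propan-2-yl)bicyclo[5.3.0]decan-6-yl 3,4-dimethoxybenzoate (CNP0251065.1) | COc1ccc(C(=O)O[C@H]2C[C@@]3(C)O[C@H]3C[C@@]3(C)CC[C@@](O)(C(C)C)[C@H]23)cc1OC | target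

## Step count and least certain steps

Total step count: 22. Longest linear sequence: 22 steps (the route is linear from 1).

**Step 14 (key step).** The trisubstituted alkene carries a methyl group cis to the cyclopropane and may insert too slowly, so that unproductive opening of the siloxycyclopropane takes over. The two alkene faces may also be discriminated poorly, or in the wrong sense, if the triethylsilyloxy group behaves as the larger substituent on C4. The fallback changes the controlling element from a bulky silyl ether to a small free hydroxyl. It sets out from 22: selective removal of the tertiary triethylsilyl group (HF·pyridine, pyridine, THF, 0 °C; the tert-butyldimethylsilyl cyclopropyl ether is much slower) would give (3R,6E)-7-[1-(tert-butyldimethylsilyloxy)cyclopropyl]-6-methyl-3-(propan-2-yl)hept-6-en-1-yn-3-ol F1. Cycloaddition of F1 with [Rh(CO)2Cl]2, in which the hydroxyl is clearly smaller than isopropyl, would give the diene-ol F2. Resilylation (Et3SiOTf, 2,6-lutidine) returns to the route at 23.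

**Step 18.** Borane may add to the β face of C5=C6 as well, giving the cis-fused isomer, and the enol triflate may be attacked by borane or lost in the oxidative work-up. The fallback masks C9 as a ketal instead of an enol triflate, so that the alkene is hydroborated in a ring B without further sp2 centres and with a robust protecting group. It sets out from 24:
- Ketalisation with (Me3SiOCH2)2 and catalytic Me3SiOTf at −78 °C would give dioxolane F3.
- BH3·THF followed by NaOH/H2O2 would give the 6α-alcohol F4.
- Acylation with 33 would give ester F5.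
- PPTS in wet acetone would release keto ester F6.
- Kinetic enolisation with in situ Me3SiCl trapping, then CH2=NMe2+ I−, MeI and NaHCO3, would give α-methylene ketone F7.
- LiBH(s-Bu)3 followed by PhNTf2 returns to the route at 34.

**Step 22.** The peracid may attack the β face of C8=C9 in part or mainly, giving the epimeric epoxide. The fallback builds the epoxide in two steps with the opposite sense of oxygen delivery. It sets out from 36: N-bromosuccinimide in aqueous THF would form the bromonium ion on the face the peracid prefers, and water would open it at the tertiary C8 from the other face to give the 9β-bromo-8α-hydroxy compound F8. Ring closure with K2CO3 in MeCN, by displacement of bromide from the α face, gives 37.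

**Step 10.** The alkenyl metal may be quenched by proton transfer, or cyclopropanone may open or oligomerise before it is attacked. The fallback builds the siloxycyclopropane by cyclopropanation instead of carbonyl addition. It sets out from 14:
- Iodine–lithium exchange (to 16) and acylation with N-methoxy-N-methylacetamide would give the (E)-enone F9.
- t-BuMe2SiOTf and Et3N would give the 2-silyloxydiene F10.
- Simmons–Smith cyclopropanation (Et2Zn, CH2I2) of the electron-rich enol ether double bond returns to the route at 20.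

Further compounds
F1 | step 14 | (3R,6E)-7-[1-(tert-butyldimethylsilyloxy)cyclopropyl]-6-methyl-3-(propan-2-yl)hept-6-en-1-yn-3-ol | C#C[C@](O)(C(C)C)CC/C(C)=C/C1(O[Si](C)(C)C(C)(C)C)CC1
F2 | step 14 | (1R,4R)-9-(tert-butyldimethylsilyloxy)-1-methyl-4-(propan-2-yl)bicyclo[5.3.0]deca-5,9-dien-4-ol | CC(C)(C)[Si](C)(C)OC1=C[C@@]2(C)CC[C@@](O)(C(C)C)C2=CCC1
F3 | step 18 | ethylene ketal of 24 | C1COC2(O1)C[C@@]3(C)CC[C@@](O[Si](CC)(CC)CC)(C(C)C)C3=CCC2
F4 | step 18 | (1R,4R,5S,6S)-9,9-ethylenedioxy-1-methyl-4-(propan-2-yl)-4-(triethylsilyloxy)bicyclo[5.3.0]decan-6-ol | O[C@H]2CCC4(OCCO4)C[C@@]3(C)CC[C@@](O[Si](CC)(CC)CC)(C(C)C)[C@H]23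
F5 | step 18 | 3,4-dimethoxybenzoate of F4 | COc1ccc(C(=O)O[C@H]2CCC4(OCCO4)C[C@@]3(C)CC[C@@](O[Si](CC)(CC)CC)(C(C)C)[C@H]23)cc1OC
F6 | step 18 | (1R,4R,5S,6S)-1-methyl-9-oxo-4-(propan-2-yl)-4-(triethylsilyloxy)bicyclo[5.3.0]decan-6-yl 3,4-dimethoxybenzoate | COc1ccc(C(=O)O[C@H]2CCC(=O)C[C@@]3(C)CC[C@@](O[Si](CC)(CC)CC)(C(C)C)[C@H]23)cc1OC
F7 | step 18 | (1R,4R,5S,6S)-1-methyl-8-methylidene-9-oxo-4-(propan-2-yl)-4-(triethylsilyloxy)bicyclo[5.3.0]decan-6-yl 3,4-dimethoxybenzoate | COc1ccc(C(=O)O[C@H]2CC(=C)C(=O)C[C@@]3(C)CC[C@@](O[Si](CC)(CC)CC)(C(C)C)[C@H]23)cc1OC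
F8 | step 22 | 9β-bromo-4β,8α-dihydroxy-1,8-dimethyl-4-(propan-2-yl)bicyclo[5.3.0]decan-6α-yl 3,4-dimethoxybenzoate | COc1ccc(C(=O)O[C@H]2C[C@@](C)(O)[C@H](Br)C[C@@]3(C)CC[C@@](O)(C(C)C)[C@H]23)cc1OC
F9 | step 10 | (3E,7R)-4-methyl-7-(propan-2-yl)-7,8-bis(triethylsilyloxy)oct-3-en-2-one | CC[Si](CC)(CC)OC[C@](O[Si](CC)(CC)CC)(C(C)C)CC/C(C)=C/C(C)=O
F10 | step 10 | (3E,7R)-2-(tert-butyldimethylsilyloxy)-4-methyl-7-(propan-2-yl)-7,8-bis(triethylsilyloxy)octa-1,3-diene | CC[Si](CC)(CC)OC[C@](O[Si](CC)(CC)CC)(C(C)C)CC/C(C)=C/C(=C)O[Si](C)(C)C(C)(C)C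
A1 | alternative 1 | methyl 3,6-dimethyl-8-oxabicyclo[3.2.1]octa-2,6-diene-2-carboxylate | COC(=O)C1=C(C)C[C@@H]2O[C@H]1C=C2C
A2 | alternative 1 | 3-methylfuran | Cc1ccoc1
A3 | alternative 1 | methyl 2-diazo-3-methylbut-3-enoate | COC(=O)C(=[N+]=[N-])C(C)=C
A4 | alternative 2 | bicyclic β-hydroxy enone with C4 isopropyl carbinol, C5 methine and C7=C8 enone | O=C1C=C(C)CC[C@@]2(C)CC[C@@](O)(C(C)C)[C@H]12
A5 | alternative 2 | 3,6-dimethyl-6-(4-methyl-3-oxopentyl)cyclohept-2-en-1-one | CC(C)C(=O)CC[C@]1(C)CCC(C)=CC(=O)C1
A6 | alternative 3 | bicyclic C5=C6 silyl enol ether with C8=C9 alkene, quaternary C1 and C4 ketal | CC(C)(C)[Si](C)(C)OC1=C2C3(OCCO3)CC[C@]2(C)CC=C(C)C1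
A7 | alternative 3 | propyne | C#CC
A8 | alternative 3 | 1-[1-(tert-butyldimethylsilyloxy)ethenyl]-5-methylbicyclo[3.1.0]hexan-2-one ethylene ketal | C=C(O[Si](C)(C)C(C)(C)C)[C@]12C[C@@]1(C)CCC23OCCO3
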